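**Plan**

Feature: ring A has its acyl carbon on C1, hydroxyls on C2 and C4 and propyl on C6, so oxygen sits on every second carbon. Ring plus carboxyl carbon is therefore a folded, dehydrated 3,5,7-trioxodecanoyl chain (chain C2–C7 = ring A C1–C6) on O-4 of ring B.
Cuts, in order: ring A C1–C6 (aldol); the depside acyl–O bond (acylketene + ring B phenol); chain C6–C7 (ring A C5–C6) and chain C4–C5 (ring A C3–C4), both enolate acylations of a dioxinone.
Forward, chain: 2,2,6-trimethyldioxinone takes up an acetyl and then a butanoyl unit and so holds all ten chain carbons.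
Forward, ring B: bought as methyl divarinate and only re-decorated (4-O-benzyl, 2-O-methyl, debenzylation) to expose the 4-hydroxyl alone.
Thermolysis links chain and ring B through oxygen. Ring A, the only ring built, closes last and reveals its own hydroxyls, which therefore need no protection.
Stereochemistry: the target has no stereocentre, and the two centres of the transient cyclic aldol are erased on aromatisation.

Key step: step 8

Assumption: methyl divarinate is taken as purchasable, and all poly-β-carbonyl compounds are written in the all-keto form although they exist largely as enols.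

**Step 1**
Reactants: 1 2,2,6-trimethyl-4H-1,3-dioxin-4-one; 2 acetyl chloride
Product: 4 2,2-dimethyl-6-(2-oxopropyl)-4H-1,3-dioxin-4-one, via lithium dienolate 3 (not isolated)
Conditions: 1 (2 equiv), LiN(SiMe3)2 (2 equiv), THF, −78 °C; then 2 (1 equiv), −78 → −20 °C; aq. HCl
Reagents that add atoms: none
Why: Kinetic deprotonation of the 6-methyl group gives dienolate 3, which is C-acylated at its exocyclic carbon by the acid chloride (vinylogous Claisen-type acylation of a dioxinone dienolate), while the surplus dienolate absorbs the more acidic proton of 4 so that a second acylation is avoided.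

**Step 2**
Reactants: 5 butanoyl chloride
Product: 6 N-methoxy-N-methylbutanamide
Conditions: MeNH(OMe)·HCl, K2CO3, CH2Cl2/H2O, 0 °C → rt
Reagents that add atoms: N,O-dimethylhydroxylamine hydrochloride, CNOC.Cl
Why: Schotten–Baumann N-acylation of the hydroxylamine by the acid chloride is fast at 0 °C, and the carbonate takes up both equivalents of HCl.

**Step 3**
Reactants: 4 2,2-dimethyl-6-(2-oxopropyl)-4H-1,3-dioxin-4-one; 6 N-methoxy-N-methylbutanamide
Product: 9 6-(2,4-dioxoheptyl)-2,2-dimethyl-4H-1,3-dioxin-4-one, via dilithium dianion 7 (not isolated), via tetrahedral adduct 8 (not isolated)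
Conditions: LiN(i-Pr)2 (2.2 equiv), THF, −78 → −40 °C; then 6, −40 → −10 °C; aq. HCl, 0 °C
Reagents that add atoms: none
Why: Double deprotonation gives dianion 7, which reacts at its last-formed, most nucleophilic terminal carbon (γ-acylation of a 1,3-dicarbonyl dianion), and the Weinreb ketone synthesis stores the new carbonyl as chelate 8 until the acid quench, so the very acidic product never meets unreacted dianion.

**Step 4**
Reactants: 10 methyl 2,4-dihydroxy-6-propylbenzoate (methyl divarinate)
Product: 11 methyl 4-(benzyloxy)-2-hydroxy-6-propylbenzoate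
Conditions: BnBr (1.05 equiv), K2CO3, acetone, reflux
Reagents that add atoms: benzyl bromide, BrCc1ccccc1
Why: In this Williamson ether synthesis the 2-hydroxyl is held in a hydrogen bond to the neighbouring ester carbonyl, so one equivalent of benzyl bromide with a weak base should alkylate only the free, more acidic 4-hydroxyl.

**Step 5**
Reactants: 11 methyl 4-(benzyloxy)-2-hydroxy-6-propylbenzoate
Product: 12 methyl 4-(benzyloxy)-2-methoxy-6-propylbenzoate
Conditions: MeI (excess), K2CO3, DMF, 50 °C
Reagents that add atoms: methyl iodide, CI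
Why: With no other acidic site left, excess methyl iodide and carbonate in a dipolar aprotic solvent should break the chelate and methylate the 2-hydroxyl (Williamson ether synthesis).

**Step 6**
Reactants: 12 methyl 4-(benzyloxy)-2-methoxy-6-propylbenzoate
Product: 13 methyl 4-hydroxy-2-methoxy-6-propylbenzoate
Conditions: H2 (1 atm), 10% Pd/C, EtOAc, rt
Reagents that add atoms: none
Why: Catalytic hydrogenolysis cleaves only the benzylic C–O bond and leaves the methyl ether, methyl ester and arene untouched.

**Step 7**
Reactants: 9 6-(2,4-dioxoheptyl)-2,2-dimethyl-4H-1,3-dioxin-4-one; 13 methyl 4-hydroxy-2-methoxy-6-propylbenzoate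
Product: 15 3-methoxy-4-(methoxycarbonyl)-5-propylphenyl 3,5,7-trioxodecanoate, via acylketene 14 (not isolated)
Conditions: 13 (2 equiv, ca. 0.5 M), toluene, 110 °C, slow addition of 9, short hold; evaporation, surplus 13 left in
Reagents that add atoms: none
Why: Retro-hetero-Diels–Alder loss of acetone from the dioxinone gives acylketene 14, which adds the phenol O–H under neutral conditions as in the known acetoacetylation of phenols by dioxinones, and a large local excess of phenol over ketene favours this bimolecular capture over closure by the chain C5 enol oxygen.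

**Step 8**
Reactants: 15 3-methoxy-4-(methoxycarbonyl)-5-propylphenyl 3,5,7-trioxodecanoate
Product: 17 3-methoxy-4-(methoxycarbonyl)-5-propylphenyl 2,4-dihydroxy-6-propylbenzoate (target), via cyclic aldol 16 (not isolated)
Conditions: Et3N (1.5 equiv), CH2Cl2, 0 °C → rt; then CF3CO2H, rt
Reagents that add atoms: none
Why: Proposed new method: Et3N interconverts the enolates of 15 rapidly, so closure rates and not acidities decide, and the enolate centred on chain C2 adds to the chain C7 ketone to give aldol 16, after which CF3CO2H expels the tertiary hydroxyl as water and the two remaining ring ketones enolise, so that chain C2–C7 become ring A C1–C6 and the new bond is ring A C1–C6. The closest known reaction type is the base-then-acid aldol aromatisation of alkyl 3,5,7-trioxoalkanoates made from diketo-dioxinones and alcohols, and the untested element is the aryl ester, whose phenoxide can depart. Ring A closes in the 6-(enolendo)-exo-trig mode. The two stereocentres of 16 arise without control and both vanish on aromatisation, so none has to be steered. The step needs the C2-to-C7 aldol to outrun Claisen closure from C6 onto C1, lactonisation by the C5 enol oxygen onto C1 and E1cB loss of the phenoxide from the C2 enolate, all of which would release 13. In its favour, C7 is a true ketone next to an unactivated propyl group while C1 is an ester carbonyl conjugated with the C3 enol, the ring B ester is twisted out of the ring plane by its methoxy and propyl neighbours and so lends the phenoxide little extra stabilisation, a tertiary amine at or below room temperature forms no more than a monoanion, the surplus 13 left from step 7 can re-add to any ketene that forms, and the acid dehydration makes the aldol channel irreversible.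

**Compound list**

1 | 2,2,6-trimethyl-4H-1,3-dioxin-4-one | CC1=CC(=O)OC(C)(C)O1 | starting material
2 | acetyl chloride | CC(=O)Cl | starting material
3 | lithium dienolate of 1 (lithium 2,2-dimethyl-6-methylidene-6H-1,3-dioxin-4-olate) | [Li+].[O-]C1=CC(=C)OC(C)(C)O1 | intermediate
4 | 2,2-dimethyl-6-(2-oxopropyl)-4H-1,3-dioxin-4-one | CC(=O)CC1=CC(=O)OC(C)(C)O1 | intermediate
5 | butanoyl chloride | CCCC(=O)Cl | starting material
6 | N-methoxy-N-methylbutanamide | CCCC(=O)N(C)OC | intermediate
7 | dilithium dianion of 4 (bis-enolate, charges on the side-chain oxygen and the dioxinone C4 oxygen) | [Li+].[Li+].C=C([O-])C=C1C=C([O-])OC(C)(C)O1 | intermediate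
8 | dilithium salt of the tetrahedral adduct of 7 to 6 (racemic) | [Li+].[Li+].CCCC([O-])(N(C)OC)CC(=O)C=C1C=C([O-])OC(C)(C)O1 | intermediate
9 | 6-(2,4-dioxoheptyl)-2,2-dimethyl-4H-1,3-dioxin-4-one | CCCC(=O)CC(=O)CC1=CC(=O)OC(C)(C)O1 | intermediate
10 | methyl 2,4-dihydroxy-6-propylbenzoate (methyl divarinate) | CCCc1cc(O)cc(O)c1C(=O)OC | starting material
11 | methyl 4-(benzyloxy)-2-hydroxy-6-propylbenzoate | CCCc1cc(OCc2ccccc2)cc(O)c1C(=O)OC | intermediate
12 | methyl 4-(benzyloxy)-2-methoxy-6-propylbenzoate | CCCc1cc(OCc2ccccc2)cc(OC)c1C(=O)OC | intermediate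
13 | methyl 4-hydroxy-2-methoxy-6-propylbenzoate | CCCc1cc(O)cc(OC)c1C(=O)OC | intermediate
14 | (3,5-dioxooctanoyl)ketene (dec-1-ene-1,3,5,7-tetraone) | CCCC(=O)CC(=O)CC(=O)C=C=O | intermediate
15 | 3-methoxy-4-(methoxycarbonyl)-5-propylphenyl 3,5,7-trioxodecanoate | CCCC(=O)CC(=O)CC(=O)CC(=O)Oc1cc(CCC)c(C(=O)OC)c(OC)c1 | intermediate
16 | 3-methoxy-4-(methoxycarbonyl)-5-propylphenyl 2-hydroxy-4,6-dioxo-2-propylcyclohexane-1-carboxylate (racemic mixture of diastereomers) | CCCC1(O)CC(=O)CC(=O)C1C(=O)Oc1cc(CCC)c(C(=O)OC)c(OC)c1 | intermediate
17 | 3-methoxy-4-(methoxycarbonyl)-5-propylphenyl 2,4-dihydroxy-6-propylbenzoate (CNP0177078.0, achiral) | CCCc1cc(O)cc(O)c1C(=O)Oc1cc(CCC)c(C(=O)OC)c(OC)c1 | target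

**Counts**

Total steps: 8. Longest linear sequence: 5 steps (10 → 11 → 12 → 13 → 15 → 17, steps 4–8).

**Steps most likely to fail**

Step 8. Departure of the ring B phenoxide from the enolised chain may be faster than the aldol closure. It can occur by elimination to the ketene, by lactonisation through the C5 enol oxygen or by Claisen closure from C6. Adding the acid too early may also trigger cyclodehydration of the triketone segment through oxygen. The fallback uses only known depside chemistry, sets out from 10 and 13 and comes back at 17. Methyl divarinate 10 is benzylated twice (BnBr, K2CO3, DMF, 60 °C) to methyl 2,4-bis(benzyloxy)-6-propylbenzoate F1. The hindered ester is saponified (KOH, aq. DMSO, 90 °C, then acid) to 2,4-bis(benzyloxy)-6-propylbenzoic acid F2. The acid is activated with (CF3CO)2O in toluene at rt as 2,4-bis(benzyloxy)-6-propylbenzoic trifluoroacetic anhydride F3, which acylates phenol 13 to give 3-methoxy-4-(methoxycarbonyl)-5-propylphenyl 2,4-bis(benzyloxy)-6-propylbenzoate F4. Hydrogenolysis (H2, Pd/C, EtOAc) then frees both hydroxyls and gives 17.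

Step 7. Capture of the ketene by a weakly nucleophilic phenol may be too slow. Closure through the C5 enol oxygen, or thermal reversal of the aryl ester at 110 °C, would then drain the material. The fallback reverses the order of events (ring first, ester second), sets out from 9 and 13 and comes back at 17. Diketo-dioxinone 9 is aromatised on its own (Et3N, CH2Cl2, rt) to 7-hydroxy-2,2-dimethyl-5-propyl-4H-1,3-benzodioxin-4-one F5. This is benzylated (BnBr, K2CO3, acetone) to 7-(benzyloxy)-2,2-dimethyl-5-propyl-4H-1,3-benzodioxin-4-one F6. Irradiation (300 nm, CH2Cl2, rt) with excess 13 expels acetone and forms 3-(benzyloxy)-6-(oxomethylidene)-5-propylcyclohexa-2,4-dien-1-one F7. The phenol traps this quinoketene, in the known photochemical depside formation, to give 3-methoxy-4-(methoxycarbonyl)-5-propylphenyl 4-(benzyloxy)-2-hydroxy-6-propylbenzoate F8. Hydrogenolysis (H2, Pd/C, EtOAc) gives 17.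

Step 3. Incomplete second deprotonation, proton exchange with the acyl donor, and premature base- or silica-induced aromatisation during isolation may erode the material. The fallback changes the oxidation level of the electrophile, sets out from 4 and comes back at 9. Dianion 7, made as in step 3, is added to butanal (THF, −78 °C) in an aldol addition that gives racemic 6-(4-hydroxy-2-oxoheptyl)-2,2-dimethyl-4H-1,3-dioxin-4-one F9. Dess–Martin oxidation (CH2Cl2, rt) of the secondary alcohol then delivers 9 under non-basic conditions.

**Further compounds**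

F1 | step 8 | methyl 2,4-bis(benzyloxy)-6-propylbenzoate | CCCc1cc(OCc2ccccc2)cc(OCc2ccccc2)c1C(=O)OC
F2 | step 8 | 2,4-bis(benzyloxy)-6-propylbenzoic acid | CCCc1cc(OCc2ccccc2)cc(OCc2ccccc2)c1C(=O)O
F3 | step 8 | 2,4-bis(benzyloxy)-6-propylbenzoic trifluoroacetic anhydride | CCCc1cc(OCc2ccccc2)cc(OCc2ccccc2)c1C(=O)OC(=O)C(F)(F)F
F4 | step 8 | 3-methoxy-4-(methoxycarbonyl)-5-propylphenyl 2,4-bis(benzyloxy)-6-propylbenzoate | CCCc1cc(OCc2ccccc2)cc(OCc2ccccc2)c1C(=O)Oc1cc(CCC)c(C(=O)OC)c(OC)c1
F5 | step 7 | 7-hydroxy-2,2-dimethyl-5-propyl-4H-1,3-benzodioxin-4-one | CCCc1cc(O)cc2OC(C)(C)OC(=O)c12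
F6 | step 7 | 7-(benzyloxy)-2,2-dimethyl-5-propyl-4H-1,3-benzodioxin-4-one | CCCc1cc(OCc3ccccc3)cc2OC(C)(C)OC(=O)c12
F7 | step 7 | 3-(benzyloxy)-6-(oxomethylidene)-5-propylcyclohexa-2,4-dien-1-one | CCCC1=CC(OCc2ccccc2)=CC(=O)C1=C=O
F8 | step 7 | 3-methoxy-4-(methoxycarbonyl)-5-propylphenyl 4-(benzyloxy)-2-hydroxy-6-propylbenzoate | CCCc1cc(OCc2ccccc2)cc(O)c1C(=O)Oc1cc(CCC)c(C(=O)OC)c(OC)c1
F9 | step 3 | 6-(4-hydroxy-2-oxoheptyl)-2,2-dimethyl-4H-1,3-dioxin-4-one (racemic) | CCCC(O)CC(=O)CC1=CC(=O)OC(C)(C)O1
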